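## The problem

The target is a 2',4'-dihydroxy-6'-methoxychalcone whose ring A carries, at the carbon between its two hydroxyl groups, an open 1,7-diphenylhept-2-enyl chain bound through C1 (chain numbered from the benzylic methine C1 to the phenethyl CH2 C7). No ring has to be built: the task is to join a seven-carbon chain and a cinnamoyl group to a very electron-rich, finally pentasubstituted benzene ring. Two stereocentres must be set, the doubly benzylic and allylic methine C1 (R) and the carbinol C5 (S). They lie 1,5 to each other across the E C2=C3 alkene, too far for direct induction, so C5 is either made independently or reached by relay through a temporary stereocentre next to C1. The C1–H bond is acidic and weak, and the alkene would gain conjugation with two arenes if it moved, so strong base, metal hydrides, radicals and hot acid all threaten C1 and the alkene position. The enone is a Michael acceptor that the neighbouring 2'-hydroxyl can close to a flavanone, and the phenols and the homoallylic alcohol dislike oxidants and strong acid, so the chalcone is best completed last on a protected ring A. Once the chain sits between two identical oxygen substituents the two remaining positions of ring A are equivalent, so the acyl group can enter without a regiochemical question. The feature that opens the key step is that C1, its phenyl ring and the E C2=C3 alkene form an (E)-4,4-diarylbut-2-enyl unit: such a unit arises when a 4-aryl vinylcarbenoid takes an allylic C–H bond of cyclohexa-1,3-diene with allylic transposition, the phenyl ring entering as a cyclohexa-2,5-dienyl group that is aromatised afterwards.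

## Retrosynthesis

**Target 24 to chalcone 23.** The two phenolic O–H bonds are traced back to methoxymethyl (MOM) ethers. Cleaving them last keeps ring A inert to base, hydride and organometallic reagents throughout. The alternative of freeing the phenols before acylation would force a Friedel–Crafts reaction in the presence of the alcohol and the alkene. The forward step needs only acid mild enough to spare the enone and the carbinol.

**23 to aryl bromide 20 and Weinreb amide 21.** The bond between ring A and the carbonyl carbon is cut. Against an aldol cut of the enone this saves the separate introduction of an acetyl group. The precursor loses the whole cinnamoyl unit. The aryl anion must be generated without touching C1–H, which is why bromine–lithium exchange at −78 °C (to aryllithium 22) is preferred to direct deprotonation of the ring.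

**20 to alcohol 19.** The C–Br bond is cut. The two open positions of ring A are equivalent and lie between a methoxy and a MOM-oxy group, so electrophilic bromination can give only one product. The step must leave the chain alkene alone.

**19 to allylboronate 15 and 3-phenylpropanal 16.** The C4–C5 bond is cut with allylic transposition. A linear allyl-metal reagent would bond through the wrong carbon, and a metathesis cut at C2=C3 would discard two carbons of the chain. A boronate carrying boron at C3 returns the alkene to C2=C3 on addition and passes its configuration on to C5. The forward reaction must give the E alkene and transfer chirality cleanly, which is asked of the borinic ester 18 formed from 15 through the borate 17.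

**15 to carbonate 14, alcohol 13 and enoate 12.** The C3–B bond is cut. The allylic carbonate is the substrate for copper-catalysed γ-borylation and comes from the enoate by reduction and acylation. All four carbons of the butenoate are kept. The borylation must be γ-selective and give the 3R centre next to the existing one.

**12 to cyclohexadiene 11.** The phenyl ring is traced back to a cyclohexa-2,5-dienyl group. Benzene offers no C–H bond that a carbenoid takes selectively, whereas the diene does, and dehydrogenation is easy. The oxidant must not abstract the C4–H.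

**11 to diazoester 9 and cyclohexa-1,3-diene 10 (key step).** The bond from C4 of the butenoate (C1 of the target) to the future phenyl ipso carbon is cut. Cutting the C1–ring A bond instead would use Friedel–Crafts or quinone methide chemistry on a ring that is itself a nucleophile. The cut chosen here removes the stereocentre and leaves a flat, achiral diazoester and a commodity diene. The forward reaction must be enantioselective and must occur at the vinylogous carbon.

**9 back to 5-methoxybenzene-1,3-diol 1.** Diazo transfer leads to ester 8 and acid 7. A Wittig cut of the styrenyl C=C gives aldehyde 4 and phosphonium salt 5 (through ylide 6). The formyl group comes from lithiation of the bis-MOM ether 2 (through aryllithium 3), and 2 from 1.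

## Roads not taken

**Alternative 1:** The C1–C2 bond is cut. The benzhydrol A1 loses water to the ortho-quinone methide A2, and the E-alkenylboronate A3 adds to its exocyclic carbon under a chiral 3,3'-dibromo-BINOL catalyst to give A4.
- Merits: the route is highly convergent, uses the native reactivity of the phloroglucinol ring, needs no phenol protection, and takes C5 from a separately made building block, so the two centres are set independently. It would be clearly shorter than the chosen plan.
- Weak points: A2 carries a second hydroxyl and a para-methoxy group, which stabilise it strongly and make it a weak electrophile. The open positions of ring A in A1 and A4 are nucleophilic enough to attack A2, so oligomerisation competes. The known scope covers simpler quinone methides. After A4 the cinnamoyl group would still have to be placed on a free resorcinol bearing the alkene, or the phenols protected again.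
- Comparison: the chosen plan is longer and relays C5 instead of importing it. Against this it sets C1 by a catalyst-controlled step with a close analogue in the 4-aryl series, never generates an electrophile that ring A can intercept, and keeps ring A protected for a clean endgame.

**Alternative 2:** The bond between the carbonyl carbon and the α-carbon of the enone is cut. The salicylaldehyde A5 adds its formyl C–H across ethynylbenzene A6 under [RhCl(cod)]2, 1,1'-bis(diphenylphosphino)ferrocene and Na2CO3 to give A7.
- Merits: the step is atom-economic, the E enone follows from syn addition, the ortho-hydroxyl serves as directing group, and no organolithium comes near C1–H. In that last respect it is gentler than the lithiation used here.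
- Weak points: it is only an endgame and leaves both stereocentres and the chain to other chemistry. The formyl group must first be placed on the finished ring A. Hydride species of monovalent rhodium can move the C2=C3 alkene into conjugation through the weak C1–H, which would erase C1. Decarbonylation and a final desilylation add further losses.
- Comparison: the step count of the endgame is the same as bromination, acylation and deprotection. The chosen plan gives up catalysis but runs at −78 °C with no metal hydride present.

**Alternative 3:** The C3–C4 bond is cut. The N-hydroxyphthalimide ester A8 loses CO2 and couples with the E-alkenyl bromide A9 under NiBr2(dme), 4,4'-di-tert-butyl-2,2'-bipyridine and zinc to give A10.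
- Merits: C5 comes from an easily made β-silyloxy acid, the alkene geometry is retained, and the conditions are mild. Decoupling C5 from C1 is a real advantage over the relay used here.
- Weak points: A9 still needs C1 set by a separate asymmetric step, which is the harder centre. The alkylnickel intermediate carries a β-silyloxy group that can be eliminated. Radical or low-valent nickel species can abstract the C1–H of A9 or A10.
- Comparison: the chosen plan makes C1 first in the key step and uses the ester carbon of that step as C4, where Alternative 3 would most plausibly reach A9 by cutting that carbon off again.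

Key step: step 6

Assumption: the rhodium carbenoid of step 6 and the organocopper species of step 10 exist only on the catalyst and are described in the Why lines, not counted as compounds; phosphonium salt 5 and Weinreb amide 21 are taken as catalogue reagents.

## Route

Step 1
Reactants: 1 5-methoxybenzene-1,3-diol
Product: 2 1-methoxy-3,5-bis(methoxymethoxy)benzene
Conditions: MOMCl (2.5 equiv), i-Pr2NEt (3 equiv), CH2Cl2, 0 °C to rt
Reagents that add atoms: chloromethyl methyl ether, COCCl
Why: O-alkylation of both phenols to acetal ethers (MOM protection); the ethers later direct lithiation and withstand the base, hydride, carbenoid and organometallic steps.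

Step 2
Reactants: 2 1-methoxy-3,5-bis(methoxymethoxy)benzene
Product: 4 4-methoxy-2,6-bis(methoxymethoxy)benzaldehyde, via aryllithium 3 (not isolated)
Conditions: n-BuLi (1.1 equiv), THF, 0 °C; DMF, 0 °C to rt; aq NH4Cl
Reagents that add atoms: N,N-dimethylformamide, CN(C)C=O
Why: Directed ortho-metalation; the position between the two MOM ethers is coordinated from both sides and should lithiate in preference to the positions next to the weaker methoxy director, and DMF formylates the aryllithium.

Step 3
Reactants: 4 4-methoxy-2,6-bis(methoxymethoxy)benzaldehyde; 5 (2-carboxyethyl)triphenylphosphonium bromide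
Product: 7 (3E)-4-[4-methoxy-2,6-bis(methoxymethoxy)phenyl]but-3-enoic acid, via carboxylate ylide 6 (not isolated)
Conditions: 5 (1.3 equiv), NaN(SiMe3)2 (2.6 equiv), THF, 0 °C; 4, 0 °C to rt; dilute aq HCl to pH 4
Reagents that add atoms: none
Why: Wittig olefination; ylides carrying a carboxylate favour the E alkene with aromatic aldehydes, and the alkene stays β,γ because the product is held as its carboxylate. Any Z isomer should be removed by crystallisation or equilibrated with catalytic iodine after step 4.

Step 4
Reactants: 7 (3E)-4-[4-methoxy-2,6-bis(methoxymethoxy)phenyl]but-3-enoic acid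
Product: 8 methyl (3E)-4-[4-methoxy-2,6-bis(methoxymethoxy)phenyl]but-3-enoate
Conditions: MeI, KHCO3, DMF, rt
Reagents that add atoms: iodomethane, CI
Why: SN2 O-methylation of the carboxylate; the weak base should not move the styrenyl alkene, and the acid-free conditions spare the MOM ethers.

Step 5
Reactants: 8 methyl (3E)-4-[4-methoxy-2,6-bis(methoxymethoxy)phenyl]but-3-enoate
Product: 9 methyl (3E)-2-diazo-4-[4-methoxy-2,6-bis(methoxymethoxy)phenyl]but-3-enoate
Conditions: p-ABSA (1.2 equiv), DBU (1.3 equiv), MeCN, 0 °C
Reagents that add atoms: 4-acetamidobenzenesulfonyl azide, CC(=O)Nc1ccc(cc1)S(=O)(=O)N=[N+]=[N-]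
Why: Regitz diazo transfer to the CH2 group activated by ester and alkene, the standard entry to 4-aryl vinyldiazoacetates; 9 should be kept cold and used promptly because such compounds slowly close to pyrazoles.

Step 6
Reactants: 9 methyl (3E)-2-diazo-4-[4-methoxy-2,6-bis(methoxymethoxy)phenyl]but-3-enoate; 10 cyclohexa-1,3-diene
Product: 11 methyl (2E,4R)-4-(cyclohexa-2,5-dien-1-yl)-4-[4-methoxy-2,6-bis(methoxymethoxy)phenyl]but-2-enoate
Conditions: Rh2(S-DOSP)4 (1 mol %), 10 (5 equiv), 2,2-dimethylbutane with a little PhCF3, slow addition of 9, −20 °C to rt
Reagents that add atoms: none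
Why: Rh2(S-DOSP)4, a chiral tetraprolinate of divalent rhodium, decomposes 9 with loss of N2 to a donor/acceptor vinylcarbenoid. In its s-cis form this takes up an allylic C–H bond of 10: hydride shift from the CH2 group to the carbenoid carbon runs concertedly, though asynchronously, with C–C bond formation between the vinylogous carbon (C4 of the butenoate) and the central carbon of the developing pentadienyl unit, through an ordered chair-like six-centre array, so that the net result equals C–H insertion followed by Cope rearrangement without that intermediate being formed. The closest known reaction type is this same combined C–H functionalization/Cope rearrangement of methyl 4-aryl-2-diazobut-3-enoates with cyclohexa-1,3-diene under the same catalyst; only the 2,6-dioxygenated aryl group is new. No ring is closed: one C–C bond, the skipped 1,4-diene and the E enoate (fixed by the cyclic array) are formed. The single new stereocentre, C4, is controlled by the prolinate ligands, which leave one face of the carbenoid open; in the 4-aryl series the S catalyst places aryl, alkenyl and cyclohexadienyl groups in the spatial order that corresponds to 4R here, and Rh2(R-DOSP)4 is at hand should the flanked aryl group reverse the sense. The step needs vinylogous instead of carbenoid-carbon reactivity and C–H functionalization instead of cyclopropanation or [4+3] annulation of the diene; the E aryl group at the vinyl terminus, the highly activated allylic C–H of a cis-diene, excess diene, slow addition and a hydrocarbon solvent should secure both. Because the aryl group is trans to the carbenoid carbon across the alkene, the MOM ethers cannot be reached intramolecularly.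

Step 7
Reactants: 11 methyl (2E,4R)-4-(cyclohexa-2,5-dien-1-yl)-4-[4-methoxy-2,6-bis(methoxymethoxy)phenyl]but-2-enoate
Product: 12 methyl (2E,4R)-4-[4-methoxy-2,6-bis(methoxymethoxy)phenyl]-4-phenylbut-2-enoate
Conditions: DDQ (1.05 equiv), PhMe, 0 °C to rt
Reagents that add atoms: none
Why: Dehydrogenative aromatisation; DDQ abstracts hydride from the doubly allylic CH2 of the 1,4-diene and proton loss gives the phenyl ring. The C4–H should survive because the flanking MOM ethers hold ring A out of overlap with it and only one equivalent of oxidant is used cold.

Step 8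
Reactants: 12 methyl (2E,4R)-4-[4-methoxy-2,6-bis(methoxymethoxy)phenyl]-4-phenylbut-2-enoate
Product: 13 (2E,4R)-4-[4-methoxy-2,6-bis(methoxymethoxy)phenyl]-4-phenylbut-2-en-1-ol
Conditions: i-Bu2AlH (2.5 equiv), CH2Cl2, −78 °C; aq potassium sodium tartrate
Reagents that add atoms: none
Why: 1,2-Reduction of the enoate to the allylic alcohol by a non-basic hydride, so that the acidic γ-hydrogen at C4 and the alkene geometry are not disturbed.

Step 9
Reactants: 13 (2E,4R)-4-[4-methoxy-2,6-bis(methoxymethoxy)phenyl]-4-phenylbut-2-en-1-ol
Product: 14 (2E,4R)-4-[4-methoxy-2,6-bis(methoxymethoxy)phenyl]-4-phenylbut-2-en-1-yl methyl carbonate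
Conditions: ClCO2Me, pyridine, CH2Cl2, 0 °C
Reagents that add atoms: methyl chloroformate, COC(=O)Cl
Why: O-acylation of the primary allylic alcohol; the carbonate is the leaving group for the copper-catalysed substitution and releases the methoxide that turns the catalyst over.

Step 10
Reactants: 14 (2E,4R)-4-[4-methoxy-2,6-bis(methoxymethoxy)phenyl]-4-phenylbut-2-en-1-yl methyl carbonate
Product: 15 2-[(3R,4R)-4-[4-methoxy-2,6-bis(methoxymethoxy)phenyl]-4-phenylbut-1-en-3-yl]-4,4,5,5-tetramethyl-1,3,2-dioxaborolane
Conditions: B2pin2 (2 equiv), CuCl (5 mol %), chiral N-heterocyclic carbene ligand from its imidazolinium salt (enantiomer chosen for 3R), NaOMe (0.8 equiv), THF, −30 °C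
Reagents that add atoms: bis(pinacolato)diboron, CC1(C)OB(OC1(C)C)B1OC(C)(C)C(C)(C)O1
Why: Copper-catalysed γ-selective boryl substitution (SN2') of an E-allylic carbonate: the boryl complex of monovalent copper adds boron to C3 and copper to C2, and β-elimination of the carbonate gives the terminal alkene. The chiral ligand sets C3, its sense to be checked against an achiral Xantphos catalyst that reveals the intrinsic bias of the neighbouring centre. The two C3 epimers are diastereomers at adjacent carbons and should be separable at this stage.

Step 11
Reactants: 15 2-[(3R,4R)-4-[4-methoxy-2,6-bis(methoxymethoxy)phenyl]-4-phenylbut-1-en-3-yl]-4,4,5,5-tetramethyl-1,3,2-dioxaborolane; 16 3-phenylpropanal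
Product: 19 (3S,5E,7R)-7-[4-methoxy-2,6-bis(methoxymethoxy)phenyl]-1,7-diphenylhept-5-en-3-ol, via lithium butylborate complex 17 (not isolated), via trifluoroacetoxy borinic ester 18 (not isolated)
Conditions: n-BuLi (1.1 equiv), THF, −78 °C; (CF3CO)2O (1.2 equiv); 16 (1.5 equiv), −78 °C to rt; 1 M aq NaOH
Reagents that add atoms: none
Why: Allylboration with an α-substituted allylboron reagent through a chair transition state: butyllithium adds to boron, trifluoroacetic anhydride opens the pinacolate to the more Lewis-acidic borinic ester 18, and this transfers the allyl group to 16 with the aldehyde chain and the C3 substituent both equatorial. That arrangement gives the E alkene and converts 3R of 15 into 3S of 19 (C5 of the target); C7 is not involved.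

Step 12
Reactants: 19 (3S,5E,7R)-7-[4-methoxy-2,6-bis(methoxymethoxy)phenyl]-1,7-diphenylhept-5-en-3-ol
Product: 20 (3S,5E,7R)-7-[3-bromo-4-methoxy-2,6-bis(methoxymethoxy)phenyl]-1,7-diphenylhept-5-en-3-ol
Conditions: NBS (1.0 equiv), MeCN, −20 °C, dark
Reagents that add atoms: N-bromosuccinimide, O=C1CCC(=O)N1Br
Why: Electrophilic aromatic bromination; the two open positions of ring A are equivalent and far more nucleophilic than the disubstituted alkene, so one equivalent at low temperature should give a single monobromide.

Step 13
Reactants: 20 (3S,5E,7R)-7-[3-bromo-4-methoxy-2,6-bis(methoxymethoxy)phenyl]-1,7-diphenylhept-5-en-3-ol; 21 (2E)-N-methoxy-N-methyl-3-phenylprop-2-enamide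
Product: 23 (2E)-1-{3-[(1R,2E,5S)-5-hydroxy-1,7-diphenylhept-2-en-1-yl]-6-methoxy-2,4-bis(methoxymethoxy)phenyl}-3-phenylprop-2-en-1-one, via dilithiated aryllithium alkoxide 22 (not isolated)
Conditions: n-BuLi (2.1 equiv), THF, −78 °C, 10 min; 21 (1.3 equiv), −78 to −20 °C; aq NH4Cl
Reagents that add atoms: none
Why: The first equivalent of butyllithium deprotonates the alcohol and the second effects bromine–lithium exchange, which at −78 °C is much faster than deprotonation of the doubly benzylic C–H. The aryllithium adds 1,2 to the Weinreb amide (Weinreb ketone synthesis), whose chelated adduct prevents a second addition and releases the E enone on work-up.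

Step 14
Reactants: 23 (2E)-1-{3-[(1R,2E,5S)-5-hydroxy-1,7-diphenylhept-2-en-1-yl]-6-methoxy-2,4-bis(methoxymethoxy)phenyl}-3-phenylprop-2-en-1-one
Product: 24 (2E)-1-{2,4-dihydroxy-3-[(1R,2E,5S)-5-hydroxy-1,7-diphenylhept-2-en-1-yl]-6-methoxyphenyl}-3-phenylprop-2-en-1-one
Conditions: 3 M aq HCl, MeOH–THF, 40 °C
Reagents that add atoms: none
Why: Acid-catalysed acetal exchange with methanol removes both phenolic MOM ethers, the one next to the carbonyl being assisted by hydrogen bonding. Chalcones with one ortho-hydroxyl and one ortho-methoxy group are commonly released this way, and the mild acid should spare the carbinol and the stereocentres.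

## Compound list

1 | 5-methoxybenzene-1,3-diol | COc1cc(O)cc(O)c1 | starting material
2 | 1-methoxy-3,5-bis(methoxymethoxy)benzene | COCOc1cc(OC)cc(OCOC)c1 | intermediate
3 | [4-methoxy-2,6-bis(methoxymethoxy)phenyl]lithium | [Li]c1c(OCOC)cc(OC)cc1OCOC | intermediate
4 | 4-methoxy-2,6-bis(methoxymethoxy)benzaldehyde | COCOc1cc(OC)cc(OCOC)c1C=O | intermediate
5 | (2-carboxyethyl)triphenylphosphonium bromide | [Br-].OC(=O)CC[P+](c1ccccc1)(c1ccccc1)c1ccccc1 | starting material
6 | sodium 3-(triphenyl-λ5-phosphanylidene)propanoate | [Na+].[O-]C(=O)CC=P(c1ccccc1)(c1ccccc1)c1ccccc1 | intermediate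
7 | (3E)-4-[4-methoxy-2,6-bis(methoxymethoxy)phenyl]but-3-enoic acid | COCOc1cc(OC)cc(OCOC)c1/C=C/CC(=O)O | intermediate
8 | methyl (3E)-4-[4-methoxy-2,6-bis(methoxymethoxy)phenyl]but-3-enoate | COCOc1cc(OC)cc(OCOC)c1/C=C/CC(=O)OC | intermediate
9 | methyl (3E)-2-diazo-4-[4-methoxy-2,6-bis(methoxymethoxy)phenyl]but-3-enoate | COCOc1cc(OC)cc(OCOC)c1/C=C/C(=[N+]=[N-])C(=O)OC | intermediate
10 | cyclohexa-1,3-diene | C1=CC=CCC1 | starting material
11 | methyl (2E,4R)-4-(cyclohexa-2,5-dien-1-yl)-4-[4-methoxy-2,6-bis(methoxymethoxy)phenyl]but-2-enoate | COCOc1cc(OC)cc(OCOC)c1[C@H](/C=C/C(=O)OC)C1C=CCC=C1 | intermediate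
12 | methyl (2E,4R)-4-[4-methoxy-2,6-bis(methoxymethoxy)phenyl]-4-phenylbut-2-enoate | COCOc1cc(OC)cc(OCOC)c1[C@H](/C=C/C(=O)OC)c1ccccc1 | intermediate
13 | (2E,4R)-4-[4-methoxy-2,6-bis(methoxymethoxy)phenyl]-4-phenylbut-2-en-1-ol | COCOc1cc(OC)cc(OCOC)c1[C@H](/C=C/CO)c1ccccc1 | intermediate
14 | (2E,4R)-4-[4-methoxy-2,6-bis(methoxymethoxy)phenyl]-4-phenylbut-2-en-1-yl methyl carbonate | COCOc1cc(OC)cc(OCOC)c1[C@H](/C=C/COC(=O)OC)c1ccccc1 | intermediate
15 | 2-[(3R,4R)-4-[4-methoxy-2,6-bis(methoxymethoxy)phenyl]-4-phenylbut-1-en-3-yl]-4,4,5,5-tetramethyl-1,3,2-dioxaborolane | COCOc1cc(OC)cc(OCOC)c1[C@H]([C@@H](C=C)B1OC(C)(C)C(C)(C)O1)c1ccccc1 | intermediate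
16 | 3-phenylpropanal | O=CCCc1ccccc1 | starting material
17 | lithium butyl[(3R,4R)-4-[4-methoxy-2,6-bis(methoxymethoxy)phenyl]-4-phenylbut-1-en-3-yl](2,3-dimethylbutane-2,3-diolato)borate | [Li+].COCOc1cc(OC)cc(OCOC)c1[C@H]([C@@H](C=C)[B-]1(CCCC)OC(C)(C)C(C)(C)O1)c1ccccc1 | intermediate
18 | 2,3-dimethyl-3-(trifluoroacetoxy)butan-2-yl butyl[(3R,4R)-4-[4-methoxy-2,6-bis(methoxymethoxy)phenyl]-4-phenylbut-1-en-3-yl]borinate | COCOc1cc(OC)cc(OCOC)c1[C@H]([C@@H](C=C)B(CCCC)OC(C)(C)C(C)(C)OC(=O)C(F)(F)F)c1ccccc1 | intermediate
19 | (3S,5E,7R)-7-[4-methoxy-2,6-bis(methoxymethoxy)phenyl]-1,7-diphenylhept-5-en-3-ol | COCOc1cc(OC)cc(OCOC)c1[C@H](/C=C/C[C@@H](O)CCc1ccccc1)c1ccccc1 | intermediate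
20 | (3S,5E,7R)-7-[3-bromo-4-methoxy-2,6-bis(methoxymethoxy)phenyl]-1,7-diphenylhept-5-en-3-ol | COCOc1cc(OC)c(Br)c(OCOC)c1[C@H](/C=C/C[C@@H](O)CCc1ccccc1)c1ccccc1 | intermediate
21 | (2E)-N-methoxy-N-methyl-3-phenylprop-2-enamide | CON(C)C(=O)/C=C/c1ccccc1 | starting material
22 | lithium (3S,5E,7R)-7-[3-lithio-4-methoxy-2,6-bis(methoxymethoxy)phenyl]-1,7-diphenylhept-5-en-3-olate | COCOc1cc(OC)c([Li])c(OCOC)c1[C@H](/C=C/C[C@@H](O[Li])CCc1ccccc1)c1ccccc1 | intermediate
23 | (2E)-1-{3-[(1R,2E,5S)-5-hydroxy-1,7-diphenylhept-2-en-1-yl]-6-methoxy-2,4-bis(methoxymethoxy)phenyl}-3-phenylprop-2-en-1-one | COCOc1cc(OC)c(C(=O)/C=C/c2ccccc2)c(OCOC)c1[C@H](/C=C/C[C@@H](O)CCc1ccccc1)c1ccccc1 | intermediate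
24 | (2E)-1-{2,4-dihydroxy-3-[(1R,2E,5S)-5-hydroxy-1,7-diphenylhept-2-en-1-yl]-6-methoxyphenyl}-3-phenylprop-2-en-1-one (CNP0102625.1) | COc1cc(O)c([C@H](/C=C/C[C@@H](O)CCc2ccccc2)c2ccccc2)c(O)c1C(=O)/C=C/c1ccccc1 | target

## Step count and least certain steps

Total step count: 14. Longest linear sequence: 14 steps (1 to 24).

**Step 6 (key step).** The two MOM ethers flank the vinylogous carbon and twist ring A out of conjugation. Shielding of that carbon may divert the carbenoid to reaction at its own carbon (plain C–H insertion) or to cyclopropanation and [4+3] annulation of the diene. The altered shape may also lower the enantioselectivity, and the diazoester may close to a pyrazole before it meets the catalyst.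
Fallback: this forms the C1–ring A bond instead of the C1–phenyl bond. It sets out from 2, which is lithiated as in step 2 to 3 and transmetalated with MgBr2·OEt2 to [4-methoxy-2,6-bis(methoxymethoxy)phenyl]magnesium bromide F1. Copper-catalysed asymmetric allylic arylation (SN2') of cinnamyl bromide with F1 under CuCl and a chiral N-heterocyclic carbene ligand should give 5-methoxy-1,3-bis(methoxymethoxy)-2-[(1R)-1-phenylprop-2-en-1-yl]benzene F2. Cross-metathesis of F2 with methyl acrylate under the second-generation Hoveyda–Grubbs catalyst comes back to the route at 12.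

**Step 10.** Borylcupration must place boron on the alkene carbon next to the bulky diarylmethine. Slow addition, competing substitution without transposition, and a mismatch between the ligand and the existing centre at C4 may give a mixture at C3, which would pass into a mixture at C5.
Fallback: this sets C5 independently of C1. It sets out from 13, which undergoes cross-metathesis with excess (3S)-1-phenylhex-5-en-3-ol F3 under the second-generation Hoveyda–Grubbs catalyst in CH2Cl2 at 40 °C. F3 is made from 16 by asymmetric allylation with B-allyldiisopinocampheylborane of the enantiomer that gives the S alcohol. The E-selective exchange of the hydroxymethyl-bearing alkene terminus comes back to the route at 19, at the cost of two chain carbons lost as allyl alcohol.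

**Step 11.** The very large substituent at C3 may be pushed partly into the axial position of the chair, with loss of E selectivity and of chirality transfer. Butyllithium may also deprotonate C4–H before it adds to boron.
Fallback: this sets out from 15, which is converted with aqueous KHF2 in MeOH into potassium trifluoro[(3R,4R)-4-[4-methoxy-2,6-bis(methoxymethoxy)phenyl]-4-phenylbut-1-en-3-yl]borate F4. Treated with BF3·OEt2 and 16 in CH2Cl2 at −78 °C, F4 reacts as the allyldifluoroborane, whose small ligands on boron favour the equatorial substituent and which needs no organolithium. It comes back to the route at 19.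

**Step 14.** Under the acid that removes the MOM groups the freed 2'-hydroxyl may add to the enone (ring closure to the flavanone), or a phenol may add to the chain alkene.
Fallback: this forms the enone after the acid step. It sets out from 20, which is converted to 22 as in step 13 and quenched with N-methoxy-N-methylacetamide to give 1-{3-[(1R,2E,5S)-5-hydroxy-1,7-diphenylhept-2-en-1-yl]-6-methoxy-2,4-bis(methoxymethoxy)phenyl}ethan-1-one F5. Cleavage of the MOM ethers with HCl in MeOH gives 1-{2,4-dihydroxy-3-[(1R,2E,5S)-5-hydroxy-1,7-diphenylhept-2-en-1-yl]-6-methoxyphenyl}ethan-1-one F6. Claisen–Schmidt condensation of F6 with benzaldehyde (KOH, EtOH, rt) comes back to the route at 24.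

## Further compounds

F1 | step 6 | [4-methoxy-2,6-bis(methoxymethoxy)phenyl]magnesium bromide | Br[Mg]c1c(OCOC)cc(OC)cc1OCOC
F2 | step 6 | 5-methoxy-1,3-bis(methoxymethoxy)-2-[(1R)-1-phenylprop-2-en-1-yl]benzene | COCOc1cc(OC)cc(OCOC)c1[C@H](C=C)c1ccccc1
F3 | step 10 | (3S)-1-phenylhex-5-en-3-ol | C=CC[C@@H](O)CCc1ccccc1
F4 | step 11 | potassium trifluoro[(3R,4R)-4-[4-methoxy-2,6-bis(methoxymethoxy)phenyl]-4-phenylbut-1-en-3-yl]borate | [K+].COCOc1cc(OC)cc(OCOC)c1[C@H]([C@@H](C=C)[B-](F)(F)F)c1ccccc1
F5 | step 14 | 1-{3-[(1R,2E,5S)-5-hydroxy-1,7-diphenylhept-2-en-1-yl]-6-methoxy-2,4-bis(methoxymethoxy)phenyl}ethan-1-one | COCOc1cc(OC)c(C(C)=O)c(OCOC)c1[C@H](/C=C/C[C@@H](O)CCc1ccccc1)c1ccccc1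
F6 | step 14 | 1-{2,4-dihydroxy-3-[(1R,2E,5S)-5-hydroxy-1,7-diphenylhept-2-en-1-yl]-6-methoxyphenyl}ethan-1-one | COc1cc(O)c([C@H](/C=C/C[C@@H](O)CCc2ccccc2)c2ccccc2)c(O)c1C(C)=O
A1 | alternative 1 | 2-[hydroxy(phenyl)methyl]-5-methoxybenzene-1,3-diol | COc1cc(O)c(C(O)c2ccccc2)c(O)c1
A2 | alternative 1 | 6-benzylidene-5-hydroxy-3-methoxycyclohexa-2,4-dien-1-one | COC1=CC(=O)C(=Cc2ccccc2)C(O)=C1
A3 | alternative 1 | diethyl [(1E,4S)-4-(tert-butyldimethylsilyloxy)-6-phenylhex-1-en-1-yl]boronate | CCOB(OCC)/C=C/C[C@@H](O[Si](C)(C)C(C)(C)C)CCc1ccccc1
A4 | alternative 1 | 5-methoxy-2-[(1R,2E,5S)-5-(tert-butyldimethylsilyloxy)-1,7-diphenylhept-2-en-1-yl]benzene-1,3-diol | COc1cc(O)c([C@H](/C=C/C[C@@H](O[Si](C)(C)C(C)(C)C)CCc2ccccc2)c2ccccc2)c(O)c1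
A5 | alternative 2 | 3-[(1R,2E,5S)-5-(tert-butyldimethylsilyloxy)-1,7-diphenylhept-2-en-1-yl]-2,4-dihydroxy-6-methoxybenzaldehyde | COc1cc(O)c([C@H](/C=C/C[C@@H](O[Si](C)(C)C(C)(C)C)CCc2ccccc2)c2ccccc2)c(O)c1C=O
A6 | alternative 2 | ethynylbenzene | C#Cc1ccccc1
A7 | alternative 2 | (2E)-1-{3-[(1R,2E,5S)-5-(tert-butyldimethylsilyloxy)-1,7-diphenylhept-2-en-1-yl]-2,4-dihydroxy-6-methoxyphenyl}-3-phenylprop-2-en-1-one | COc1cc(O)c([C@H](/C=C/C[C@@H](O[Si](C)(C)C(C)(C)C)CCc2ccccc2)c2ccccc2)c(O)c1C(=O)/C=C/c1ccccc1
A8 | alternative 3 | 1,3-dioxoisoindolin-2-yl (3S)-3-(tert-butyldimethylsilyloxy)-5-phenylpentanoate | O=C(C[C@@H](O[Si](C)(C)C(C)(C)C)CCc1ccccc1)ON1C(=O)c2ccccc2C1=O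
A9 | alternative 3 | 2-[(1R,2E)-3-bromo-1-phenylprop-2-en-1-yl]-5-methoxy-1,3-bis(methoxymethoxy)benzene | COCOc1cc(OC)cc(OCOC)c1[C@H](/C=C/Br)c1ccccc1
A10 | alternative 3 | 2-[(1R,2E,5S)-5-(tert-butyldimethylsilyloxy)-1,7-diphenylhept-2-en-1-yl]-5-methoxy-1,3-bis(methoxymethoxy)benzene | COc1cc(OCOC)c([C@H](/C=C/C[C@@H](O[Si](C)(C)C(C)(C)C)CCc2ccccc2)c2ccccc2)c(OCOC)c1
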